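The chair opened the meeting on delta, the flask followed so far, by laying out its charges, the earlier runs and the questions.

| flask | starting material | second substrate | solid reagent | free catalyst | impurity | temperature | remark | time |
|---|---|---|---|---|---|---|---|---|
| delta | 0.61 M | 2 equiv | 0.90 equiv | 2.3 mol% | 15 mM | 25 °C | the very flask that is asked about, followed so far |  |
| epsilon | 0.61 M | 2 equiv | 0.90 equiv | 2.3 mol% | 15 mM | 10 °C | run made earlier |  |
| flask | 0.61 M | 2.00 equiv | 0.900 equiv | 2.3 mol% | 15 mM | 25 °C |  | 8.0 d |

- delta (time / h: target / %): 20.0: 25.6; 40.0: 27.6; 60.0: 28.2; 72.0: 28.3; 96.0: 27.7; 120: 27.8
- epsilon (time / h: target / %): 40.0: 25.5; 96.0: 29.5; 120: 30.0; 144: 29.5; 192: 31.2; 240: 30.3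

(readings scatter by 0.5 percentage points)

- cedar: at 8.0 d raise the temperature by 25 K, then wait 8.0 d
- larch: at 8.0 d add free catalyst, 50.0% of the amount charged, then wait 8.0 d
- oak: at 8.0 d take out 90% of the target then present, then wait 8.0 d
- alder: change nothing and wait 8.0 d more

- given per volume of solution although it is solid: solid reagent
- target taken out counts as made
- at the start none of the solid reagent is in solution
- additions bring no volume worth counting

- target, in percent of the starting material first charged, at 8.0 d
- the remedy with the largest gain of target, or "none" below 2 percentage points (cedar / larch / oak / alder / none)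
- target present, with what was taken out counted in, in percent of the starting material first charged, after cedar
- target present, with what was taken out counted in, in percent of the starting material first charged, after alder

The analyst reported that target in delta stops rising: the readings from 60.0 h to 120 h average 28.0%, and the epsilon readings, at 10 °C, average 30.2% from 120 h to 240 h, with any slow rise there hidden in their scatter of 0.5 percentage points. The process chemist objected that 0.900 equiv of solid reagent should have carried the flask further, so something else must have stopped it.

I, taking the minutes, pointed to the small charges: delta holds 15 mM of impurity against 14.0 mM of free catalyst, an excess of 0.970 mM. If each impurity takes one catalyst, the flask can lose its whole charge of catalyst. Dividing the rate of target formation by the rate of catalyst loss then removes time. The delta plateau over the catalyst charge gives 12.2 for N, the target made per catalyst lost, a turnover number. Epsilon gives 13.2, somewhat larger.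

The chemist replied that a flat line also fits an equilibrium, and the readings do not exclude one. I committed to catalyst loss anyway. Waiting, heating and taking out target add no catalyst, so I kept 28.0% for now, cedar and alder, with no gain from oak. Larch adds 7.01 mM of catalyst; the excess impurity takes its share and leaves 6.04 mM. Multiplied by N, that is a gain of 12 points, so I named larch.

The forecast differs from me on the remedy: it gives 28% (27.4% to 28.6%), 25.5% after cedar and 28% after alder, and names oak, reading the flask as “a reversible reaction at equilibrium”.

The simulation gives 28.0% at 8.0 d, 28.0% after cedar, 28.0% after alder, and larch as best, gaining 13 points against my 12 points, while oak gains 0 points.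

    starting material + free catalyst ⇌ catalyst intermediate A (K = 4.60 /M, k = 31.0 /M/h, Ea = 71.0 kJ/mol, ΔH = −80.0 kJ/mol)
    partner + catalyst intermediate A → free catalyst + target (k = 130 /M/h, Ea = 46.0 kJ/mol)
    second substrate + free catalyst ⇌ catalyst intermediate B (K = 3.00 /M, k = 21.0 /M/h, Ea = 49.0 kJ/mol, ΔH = −34.0 kJ/mol)
    partner + catalyst intermediate B → free catalyst + second product (k = 65.0 /M/h, Ea = 51.0 kJ/mol)
    solid reagent ⇌ partner, rate k5*(cs5 - [partner]) while solid is left; crystals form when [partner] > cs5 (solubility = 0.500 M, k = 0.440 /h)
    free catalyst + impurity → spent catalyst (k = 200 /M/h, Ea = 69.0 kJ/mol)
    (constants at 25 °C)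

Delta at 192 h holds spent catalyst at 100%. The neighbour flask, the same recipe with less impurity, holds 6.00 mM of impurity, less than its catalyst. N sets 12.0% of target against the catalyst that impurity can take, and 8.00 mM of catalyst remains beyond it. At 192 h, the neighbour flask shows spent catalyst at 42.8%, solid reagent at 0%, partner at 0 M, and target at 41.8%.

(The numbers in the tables were generated by integration for substances that don't exist, and the scatter is random.)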